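**Retrosynthetic overview** (germacrane locants: ring A = ten-membered carbocycle C1–C10, ring B = butenolide C6–C7–C11–C12–O, C13 = the CH2OAc carbon, tiglate on the C3 oxygen)
1. Enabling feature: the C8–C9 bond is the central σ-bond of the 1,5-diene C11=C7–C8–C9–C10=C1; C8 is the CH2 on the β-carbon (C7) of ring B and C9 the CH2 next to the (Z)-C1=C10 olefin of ring A, so both are primary allylic carbons that can be joined by reductive allyl–allyl coupling.
2. Ring A is closed last across C8–C9 by Ni(CO)4-mediated cyclization of the open-chain bis-allylic dibromide 21, which already carries ring B, C3, C6 and both olefins; the C13 oxygen is a silyl ether at that stage and becomes the acetate at the end.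
3. Ring B is built in one flask from γ-hydroxy ynoate 14 by carbocupration (brings C8), aldol trapping with CH2O (brings C13) and lactonization; 14 comes from enal 12 and methyl propiolate by asymmetric alkynylation (C6–C7 bond, 6R).
4. The (Z)-C1=C10 olefin and C3 come from Brown allylboration of enal 3, methacrylate ring-closing metathesis to a temporary δ-lactone, and reductive opening; 3 comes from a Wittig reaction.
5. Order of ring formation: temporary δ-lactone (steps 4–5, opened again), ring B (step 11), ring A (step 14).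

Key step: step 14

Assumption: (S,S)-ProPhenol is taken to be the ligand enantiomer that directs alkynyl transfer to the Si face of enal 12 in step 9; if the sense is the opposite, (R,R)-ProPhenol is used instead.
Assumption: the acetal carbon of the 1-ethoxyethyl group is present as both configurations from 16 to 19 and is removed in step 12.

Step 1
Reactants: 1 2,2-dimethoxyacetaldehyde; 2 2-(triphenylphosphoranylidene)propanal
Product: 3 (2E)-4,4-dimethoxy-2-methylbut-2-enal
Conditions: CH2Cl2, rt (1 used as the dried organic extract of its commercial aqueous solution)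
Reagents that add atoms: none
Why: Wittig olefination with the formyl-stabilized α-methyl ylide should give the (E)-trisubstituted enal, and the ylide should stop after one addition because the product enal is far less electrophilic than aldehyde 1.

Step 2
Reactants: 3 (2E)-4,4-dimethoxy-2-methylbut-2-enal
Product: 5 (4S,5E)-7,7-dimethoxy-5-methylhepta-1,5-dien-4-ol, via borinate ester 4 (not isolated)
Conditions: (−)-Ipc2B(allyl) (from (+)-α-pinene), Et2O, −78 °C; then 3 M NaOH, 30% H2O2, 0 °C → rt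
Reagents that add atoms: (−)-B-allyldiisopinocampheylborane, C=CCB([C@@H]1C[C@@H]2C[C@@H](C2(C)C)[C@H]1C)[C@@H]1C[C@@H]2C[C@@H](C2(C)C)[C@H]1C
Why: Brown allylboration through a chair-like six-membered transition state, in which the reagent derived from (+)-α-pinene transfers allyl to the Si face of the aldehyde, should set the (S)-carbinol that becomes C3.

Step 3
Reactants: 5 (4S,5E)-7,7-dimethoxy-5-methylhepta-1,5-dien-4-ol
Product: 6 (4S,5E)-7,7-dimethoxy-5-methylhepta-1,5-dien-4-yl 2-methylprop-2-enoate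
Conditions: methacryloyl chloride, Et3N, DMAP (cat.), CH2Cl2, 0 °C
Reagents that add atoms: methacryloyl chloride, C=C(C)C(=O)Cl
Why: DMAP-catalysed acylation of the secondary allylic alcohol installs the methacrylate that supplies C9, C10 and the C10 methyl group, with no change at the carbinol centre.

Step 4
Reactants: 6 (4S,5E)-7,7-dimethoxy-5-methylhepta-1,5-dien-4-yl 2-methylprop-2-enoate
Product: 7 (6S)-6-[(2E)-4,4-dimethoxybut-2-en-2-yl]-3-methyl-5,6-dihydro-2H-pyran-2-one
Conditions: second-generation Grubbs catalyst RuCl2(=CHPh)(H2IMes)(PCy3) (5 mol%), CH2Cl2 (5 mM), 40 °C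
Reagents that add atoms: none
Why: Ring-closing metathesis between the terminal allyl olefin and the methacrylate should close the six-membered unsaturated δ-lactone, a temporary ring that can only hold a cis olefin and so fixes the Z geometry of the future C1=C10 bond, while the conjugated trisubstituted olefin stays out of the reaction.

Step 5
Reactants: 7 (6S)-6-[(2E)-4,4-dimethoxybut-2-en-2-yl]-3-methyl-5,6-dihydro-2H-pyran-2-one
Product: 9 (2Z,5S,6E)-8,8-dimethoxy-2,6-dimethylocta-2,6-diene-1,5-diol, via lactol 8 (not isolated)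
Conditions: i-Bu2AlH (4 equiv), CH2Cl2, −78 → 0 °C; aq. KNaC4H4O6
Reagents that add atoms: none
Why: 1,2-Reduction of the unsaturated lactone by i-Bu2AlH opens the temporary ring to the (Z)-ene-1,5-diol with olefin geometry and carbinol centre unchanged, the dimethyl acetal being inert to hydride.

Step 6
Reactants: 9 (2Z,5S,6E)-8,8-dimethoxy-2,6-dimethylocta-2,6-diene-1,5-diol
Product: 10 (2E,4S,6Z)-8-{[tert-butyl(dimethyl)silyl]oxy}-1,1-dimethoxy-3,7-dimethylocta-2,6-dien-4-ol
Conditions: TBSCl (1.05 equiv), imidazole, CH2Cl2, −20 °C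
Reagents that add atoms: tert-butyl(chloro)dimethylsilane, CC(C)(C)[Si](C)(C)Cl
Why: Silylation should be selective for the unhindered primary allylic hydroxyl over the secondary one flanked by the trisubstituted olefin.

Step 7
Reactants: 10 (2E,4S,6Z)-8-{[tert-butyl(dimethyl)silyl]oxy}-1,1-dimethoxy-3,7-dimethylocta-2,6-dien-4-ol
Product: 11 (2E,4S,6Z)-8-{[tert-butyl(dimethyl)silyl]oxy}-1,1-dimethoxy-3,7-dimethylocta-2,6-dien-4-yl (2E)-2-methylbut-2-enoate
Conditions: (2E)-2-methylbut-2-enoyl chloride, pyridine, DMAP (cat.), CH2Cl2, 0 °C → rt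
Reagents that add atoms: (2E)-2-methylbut-2-enoyl chloride (tigloyl chloride), C/C=C(\C)C(=O)Cl
Why: DMAP-catalysed acylation of the remaining secondary alcohol with the (E)-configured acid chloride introduces the tiglate with retention at C3 under buffered conditions that spare the acetal and the silyl ether.

Step 8
Reactants: 11 (2E,4S,6Z)-8-{[tert-butyl(dimethyl)silyl]oxy}-1,1-dimethoxy-3,7-dimethylocta-2,6-dien-4-yl (2E)-2-methylbut-2-enoate
Product: 12 (2E,4S,6Z)-8-{[tert-butyl(dimethyl)silyl]oxy}-3,7-dimethyl-1-oxoocta-2,6-dien-4-yl (2E)-2-methylbut-2-enoate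
Conditions: oxalic acid (5% aq.), THF, 0 °C
Reagents that add atoms: water, O
Why: Mild acid hydrolysis of the allylic dimethyl acetal, which ionizes much more readily than the silyl ether or the esters, should release the (E)-enal.

Step 9
Reactants: 12 (2E,4S,6Z)-8-{[tert-butyl(dimethyl)silyl]oxy}-3,7-dimethyl-1-oxoocta-2,6-dien-4-yl (2E)-2-methylbut-2-enoate; 13 methyl prop-2-ynoate
Product: 14 methyl (4R,5E,7S,9Z)-11-{[tert-butyl(dimethyl)silyl]oxy}-4-hydroxy-6,10-dimethyl-7-{[(2E)-2-methylbut-2-enoyl]oxy}undeca-5,9-dien-2-ynoate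
Conditions: (S,S)-ProPhenol (10 mol%), Ph3P=O (20 mol%), Me2Zn (3 equiv), 13 (3 equiv), toluene, 4 °C; aq. NH4Cl
Reagents that add atoms: none
Why: In this zinc/ProPhenol-catalysed asymmetric alkynylation the dinuclear zinc alkynylide of the propiolate adds 1,2 to the enal under catalyst control on the Si face, which should set the (R)-carbinol that becomes C6 and form the C6–C7 bond.

Step 10
Reactants: 15 (tributylstannyl)methanol
Product: 16 tributyl[(1-ethoxyethoxy)methyl]stannane
Conditions: ethyl vinyl ether, PPTS (cat.), CH2Cl2, rt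
Reagents that add atoms: ethyl vinyl ether, C=COCC
Why: Acid-catalysed addition of the alcohol to the enol ether gives the mixed acetal that masks the hydroxyl during the later tin–lithium exchange.

Step 11
Reactants: 14 methyl (4R,5E,7S,9Z)-11-{[tert-butyl(dimethyl)silyl]oxy}-4-hydroxy-6,10-dimethyl-7-{[(2E)-2-methylbut-2-enoyl]oxy}undeca-5,9-dien-2-ynoate; 16 tributyl[(1-ethoxyethoxy)methyl]stannane
Product: 19 (1E,3S,5Z)-7-{[tert-butyl(dimethyl)silyl]oxy}-1-{(2R)-4-({[tert-butyl(diphenyl)silyl]oxy}methyl)-3-[(1-ethoxyethoxy)methyl]-5-oxo-2,5-dihydrofuran-2-yl}-2,6-dimethylhepta-1,5-dien-3-yl (2E)-2-methylbut-2-enoate, via alkenylcopper adduct 17 (not isolated), via hydroxymethylbutenolide 18 (not isolated)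
Conditions: 16 (4 equiv), n-BuLi, THF, −78 °C; CuBr·SMe2 (2 equiv), −78 → −40 °C; 14, −78 °C; CH2O (gas), −78 → −20 °C; aq. NH4Cl; crude 18, TBDPSCl, imidazole, CH2Cl2, 0 °C
Reagents that add atoms: formaldehyde, C=O; tert-butyl(chloro)diphenylsilane, CC(C)(C)[Si](Cl)(c1ccccc1)c1ccccc1
Why: Tin–lithium exchange gives the α-alkoxymethyllithium whose Gilman cuprate adds syn across the ynoate (carbocupration), the geometrically defined alkenylcopper is trapped at carbon by formaldehyde with retention (tandem conjugate addition–aldol), the C6 alkoxide cis to the ester lactonizes to the butenolide, and the new primary alcohol is silylated, so that C8 and C13 end up cis on the tetrasubstituted olefin and C6 is not touched.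

Step 12
Reactants: 19 (1E,3S,5Z)-7-{[tert-butyl(dimethyl)silyl]oxy}-1-{(2R)-4-({[tert-butyl(diphenyl)silyl]oxy}methyl)-3-[(1-ethoxyethoxy)methyl]-5-oxo-2,5-dihydrofuran-2-yl}-2,6-dimethylhepta-1,5-dien-3-yl (2E)-2-methylbut-2-enoate
Product: 20 (1E,3S,5Z)-1-[(2R)-4-({[tert-butyl(diphenyl)silyl]oxy}methyl)-3-(hydroxymethyl)-5-oxo-2,5-dihydrofuran-2-yl]-7-hydroxy-2,6-dimethylhepta-1,5-dien-3-yl (2E)-2-methylbut-2-enoate
Conditions: CSA (0.1 equiv), MeOH/CH2Cl2 1:1, 0 °C
Reagents that add atoms: none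
Why: Acid-catalysed methanolysis should cleave the 1-ethoxyethyl acetal and the primary allylic TBS ether together, whereas the bulkier TBDPS ether, the two esters and the butenolide should survive at 0 °C.

Step 13
Reactants: 20 (1E,3S,5Z)-1-[(2R)-4-({[tert-butyl(diphenyl)silyl]oxy}methyl)-3-(hydroxymethyl)-5-oxo-2,5-dihydrofuran-2-yl]-7-hydroxy-2,6-dimethylhepta-1,5-dien-3-yl (2E)-2-methylbut-2-enoate
Product: 21 (1E,3S,5Z)-7-bromo-1-[(2R)-3-(bromomethyl)-4-({[tert-butyl(diphenyl)silyl]oxy}methyl)-5-oxo-2,5-dihydrofuran-2-yl]-2,6-dimethylhepta-1,5-dien-3-yl (2E)-2-methylbut-2-enoate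
Conditions: CBr4, PPh3, 2,6-lutidine, CH2Cl2, −30 → 0 °C
Reagents that add atoms: carbon tetrabromide, BrC(Br)(Br)Br
Why: Appel bromination converts both primary allylic alcohols into bromides by SN2 displacement of the alkoxyphosphonium ions at low temperature, which should preserve the (Z)-olefin and avoid allylic transposition.

Step 14
Reactants: 21 (1E,3S,5Z)-7-bromo-1-[(2R)-3-(bromomethyl)-4-({[tert-butyl(diphenyl)silyl]oxy}methyl)-5-oxo-2,5-dihydrofuran-2-yl]-2,6-dimethylhepta-1,5-dien-3-yl (2E)-2-methylbut-2-enoate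
Product: 23 (6Z,9S,10E,11aR)-3-({[tert-butyl(diphenyl)silyl]oxy}methyl)-6,10-dimethyl-2-oxo-2,4,5,8,9,11a-hexahydrocyclodeca[b]furan-9-yl (2E)-2-methylbut-2-enoate, via allylnickel bromide 22 (not isolated)
Conditions: Ni(CO)4 (5 equiv, zerovalent nickel), N-methylpyrrolidone, 50 °C, argon, slow addition of 21 over 12 h (final 2 mM)
Reagents that add atoms: none
Why: Oxidative addition of zerovalent nickel to the more reactive, butenolide-activated C8–Br bond should give allylnickel bromide 22, whose unsubstituted C8 terminus then couples with the C9 allylic bromide through a bis-allyl nickel species and reductive elimination, forming C8–C9 and NiBr2. The closest known reaction type is the nickel-carbonyl-mediated cyclization of α,ω-bis-allylic dibromides to cyclic 1,5-dienes, which is established for medium and large terpenoid rings. Ring A (ten-membered) closes head-to-head between the two primary allyl termini; no new stereocentre is formed, C3 and C6 lie away from the reacting carbons and are carried through, and the C7=C11 olefin cannot change geometry because it is held in ring B. The step needs regioselectivity for C8–C9 over coupling through C11 or C1, which is secured because C11 is fully substituted, C1 is secondary, and closure through C1 would put the (E)-C4=C5 olefin into an eight-membered ring. It also needs the (Z)-C1=C10 geometry, which is installed beforehand and is expected to be the geometry that a syn/anti-equilibrating allylnickel unit adopts when a ten-membered ring closes, so equilibration should not erode it. Ring closure over oligomerization is favoured by slow addition at high dilution, and reductive 1,4-elimination from the nickel dienolate form of 22 is suppressed by carrying the C13 oxygen as a silyl ether instead of the acetate.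

Step 15
Reactants: 23 (6Z,9S,10E,11aR)-3-({[tert-butyl(diphenyl)silyl]oxy}methyl)-6,10-dimethyl-2-oxo-2,4,5,8,9,11a-hexahydrocyclodeca[b]furan-9-yl (2E)-2-methylbut-2-enoate
Product: 24 (6Z,9S,10E,11aR)-3-(hydroxymethyl)-6,10-dimethyl-2-oxo-2,4,5,8,9,11a-hexahydrocyclodeca[b]furan-9-yl (2E)-2-methylbut-2-enoate
Conditions: HF·pyridine, pyridine, THF, 0 °C → rt
Reagents that add atoms: none
Why: Fluoride-mediated desilylation under buffered, weakly acidic conditions should leave the base-sensitive butenolide (acidic C6–H) and both ester-type groups intact.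

Step 16
Reactants: 24 (6Z,9S,10E,11aR)-3-(hydroxymethyl)-6,10-dimethyl-2-oxo-2,4,5,8,9,11a-hexahydrocyclodeca[b]furan-9-yl (2E)-2-methylbut-2-enoate
Product: 25 (6Z,9S,10E,11aR)-3-[(acetyloxy)methyl]-6,10-dimethyl-2-oxo-2,4,5,8,9,11a-hexahydrocyclodeca[b]furan-9-yl (2E)-2-methylbut-2-enoate
Conditions: Ac2O, pyridine, DMAP (cat.), CH2Cl2, 0 °C
Reagents that add atoms: acetic anhydride, CC(=O)OC(C)=O
Why: DMAP-catalysed acetylation of the only free hydroxyl (primary, allylic) should give the target without touching either stereocentre.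

**Compound list**
1 | 2,2-dimethoxyacetaldehyde | COC(OC)C=O | starting material
2 | 2-(triphenylphosphoranylidene)propanal | CC(C=O)=P(c1ccccc1)(c1ccccc1)c1ccccc1 | starting material
3 | (2E)-4,4-dimethoxy-2-methylbut-2-enal | O=C/C(C)=C/C(OC)OC | intermediate
4 | (4S,5E)-7,7-dimethoxy-5-methylhepta-1,5-dien-4-yl diisopinocampheylborinate (borinate ester, not isolated) | B(O[C@@H](CC=C)/C(C)=C/C(OC)OC)([C@@H]1C[C@@H]2C[C@@H](C2(C)C)[C@H]1C)[C@@H]1C[C@@H]2C[C@@H](C2(C)C)[C@H]1C | intermediate
5 | (4S,5E)-7,7-dimethoxy-5-methylhepta-1,5-dien-4-ol | O[C@@H](CC=C)/C(C)=C/C(OC)OC | intermediate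
6 | (4S,5E)-7,7-dimethoxy-5-methylhepta-1,5-dien-4-yl 2-methylprop-2-enoate | C=C(C)C(=O)O[C@@H](CC=C)/C(C)=C/C(OC)OC | intermediate
7 | (6S)-6-[(2E)-4,4-dimethoxybut-2-en-2-yl]-3-methyl-5,6-dihydro-2H-pyran-2-one | O=C1O[C@@H](CC=C1C)/C(C)=C/C(OC)OC | intermediate
8 | (6S)-6-[(2E)-4,4-dimethoxybut-2-en-2-yl]-3-methyl-5,6-dihydro-2H-pyran-2-ol (lactol, both anomers, present as its aluminate, not isolated) | OC1O[C@@H](CC=C1C)/C(C)=C/C(OC)OC | intermediate
9 | (2Z,5S,6E)-8,8-dimethoxy-2,6-dimethylocta-2,6-diene-1,5-diol | O[C@@H](C/C=C(/C)CO)/C(C)=C/C(OC)OC | intermediate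
10 | (2E,4S,6Z)-8-{[tert-butyl(dimethyl)silyl]oxy}-1,1-dimethoxy-3,7-dimethylocta-2,6-dien-4-ol | O[C@@H](C/C=C(/C)CO[Si](C)(C)C(C)(C)C)/C(C)=C/C(OC)OC | intermediate
11 | (2E,4S,6Z)-8-{[tert-butyl(dimethyl)silyl]oxy}-1,1-dimethoxy-3,7-dimethylocta-2,6-dien-4-yl (2E)-2-methylbut-2-enoate | C/C=C(\C)C(=O)O[C@@H](C/C=C(/C)CO[Si](C)(C)C(C)(C)C)/C(C)=C/C(OC)OC | intermediate
12 | (2E,4S,6Z)-8-{[tert-butyl(dimethyl)silyl]oxy}-3,7-dimethyl-1-oxoocta-2,6-dien-4-yl (2E)-2-methylbut-2-enoate | C/C=C(\C)C(=O)O[C@@H](C/C=C(/C)CO[Si](C)(C)C(C)(C)C)/C(C)=C/C=O | intermediate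
13 | methyl prop-2-ynoate (methyl propiolate) | C#CC(=O)OC | starting material
14 | methyl (4R,5E,7S,9Z)-11-{[tert-butyl(dimethyl)silyl]oxy}-4-hydroxy-6,10-dimethyl-7-{[(2E)-2-methylbut-2-enoyl]oxy}undeca-5,9-dien-2-ynoate | C/C=C(\C)C(=O)O[C@@H](C/C=C(/C)CO[Si](C)(C)C(C)(C)C)/C(C)=C/[C@@H](O)C#CC(=O)OC | intermediate
15 | (tributylstannyl)methanol | CCCC[Sn](CCCC)(CCCC)CO | starting material
16 | tributyl[(1-ethoxyethoxy)methyl]stannane | CCCC[Sn](CCCC)(CCCC)COC(C)OCC | intermediate
17 | alkenylcopper adduct of 14: copper on C11, (1-ethoxyethoxy)methyl on C7 and cis to copper, C6 carbinol cis to the ester (drawn as the neutral organocopper, present as lithium alkoxide cuprate, not isolated) | C/C=C(\C)C(=O)O[C@@H](C/C=C(/C)CO[Si](C)(C)C(C)(C)C)/C(C)=C/[C@@H](O)/C(COC(C)OCC)=C(/[Cu])C(=O)OC | intermediate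
18 | (1E,3S,5Z)-7-{[tert-butyl(dimethyl)silyl]oxy}-1-{(2R)-3-[(1-ethoxyethoxy)methyl]-4-(hydroxymethyl)-5-oxo-2,5-dihydrofuran-2-yl}-2,6-dimethylhepta-1,5-dien-3-yl (2E)-2-methylbut-2-enoate (not isolated) | C/C=C(\C)C(=O)O[C@@H](C/C=C(/C)CO[Si](C)(C)C(C)(C)C)/C(C)=C/[C@@H]1C(COC(C)OCC)=C(CO)C(=O)O1 | intermediate
19 | (1E,3S,5Z)-7-{[tert-butyl(dimethyl)silyl]oxy}-1-{(2R)-4-({[tert-butyl(diphenyl)silyl]oxy}methyl)-3-[(1-ethoxyethoxy)methyl]-5-oxo-2,5-dihydrofuran-2-yl}-2,6-dimethylhepta-1,5-dien-3-yl (2E)-2-methylbut-2-enoate | C/C=C(\C)C(=O)O[C@@H](C/C=C(/C)CO[Si](C)(C)C(C)(C)C)/C(C)=C/[C@@H]1C(COC(C)OCC)=C(CO[Si](c2ccccc2)(c2ccccc2)C(C)(C)C)C(=O)O1 | intermediate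
20 | (1E,3S,5Z)-1-[(2R)-4-({[tert-butyl(diphenyl)silyl]oxy}methyl)-3-(hydroxymethyl)-5-oxo-2,5-dihydrofuran-2-yl]-7-hydroxy-2,6-dimethylhepta-1,5-dien-3-yl (2E)-2-methylbut-2-enoate | C/C=C(\C)C(=O)O[C@@H](C/C=C(/C)CO)/C(C)=C/[C@@H]1C(CO)=C(CO[Si](c2ccccc2)(c2ccccc2)C(C)(C)C)C(=O)O1 | intermediate
21 | (1E,3S,5Z)-7-bromo-1-[(2R)-3-(bromomethyl)-4-({[tert-butyl(diphenyl)silyl]oxy}methyl)-5-oxo-2,5-dihydrofuran-2-yl]-2,6-dimethylhepta-1,5-dien-3-yl (2E)-2-methylbut-2-enoate | C/C=C(\C)C(=O)O[C@@H](C/C=C(/C)CBr)/C(C)=C/[C@@H]1C(CBr)=C(CO[Si](c2ccccc2)(c2ccccc2)C(C)(C)C)C(=O)O1 | intermediate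
22 | allylnickel bromide from 21: nickel on the C8 allyl unit of the butenolide, C9 bromide intact (drawn in the σ-form, CO ligands omitted, not isolated) | C/C=C(\C)C(=O)O[C@@H](C/C=C(/C)CBr)/C(C)=C/[C@@H]1C(C[Ni]Br)=C(CO[Si](c2ccccc2)(c2ccccc2)C(C)(C)C)C(=O)O1 | intermediate
23 | (6Z,9S,10E,11aR)-3-({[tert-butyl(diphenyl)silyl]oxy}methyl)-6,10-dimethyl-2-oxo-2,4,5,8,9,11a-hexahydrocyclodeca[b]furan-9-yl (2E)-2-methylbut-2-enoate | C/C=C(\C)C(=O)O[C@H]1C/C=C(/C)CCC2=C(CO[Si](c3ccccc3)(c3ccccc3)C(C)(C)C)C(=O)O[C@@H]2/C=C/1C | intermediate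
24 | (6Z,9S,10E,11aR)-3-(hydroxymethyl)-6,10-dimethyl-2-oxo-2,4,5,8,9,11a-hexahydrocyclodeca[b]furan-9-yl (2E)-2-methylbut-2-enoate | C/C=C(\C)C(=O)O[C@H]1C/C=C(/C)CCC2=C(CO)C(=O)O[C@@H]2/C=C/1C | intermediate
25 | (6Z,9S,10E,11aR)-3-[(acetyloxy)methyl]-6,10-dimethyl-2-oxo-2,4,5,8,9,11a-hexahydrocyclodeca[b]furan-9-yl (2E)-2-methylbut-2-enoate (CNP0198881.1) | C/C=C(\C)C(=O)O[C@H]1C/C=C(/C)CCC2=C(COC(C)=O)C(=O)O[C@@H]2/C=C/1C | target

**Step count**
Total: 16 steps (15 on the main line, 1 for stannane 16). Longest linear sequence: 15 steps (steps 1–9 and 11–16).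

**Steps most likely to fail**

Step 14 (ring closure). What may go wrong: reductive 1,4-elimination of the C13 silyloxy group from the nickel dienolate form of the allylnickel intermediate, intermolecular coupling to oligomers instead of ring closure, or coupling through the secondary allyl terminus after syn/anti equilibration. The fallback sets out from 21 and comes back at 23, and closes the same bond by a polar alkylation instead of a reductive coupling. Dibromide 21 is treated with PhSO2Na (1.0 equiv, DMF, −20 °C), which should displace the more electrophilic, butenolide-activated bromide and give the C8 sulfone with the C9 bromide intact, (1E,3S,5Z)-1-[(2R)-3-[(benzenesulfonyl)methyl]-4-({[tert-butyl(diphenyl)silyl]oxy}methyl)-5-oxo-2,5-dihydrofuran-2-yl]-7-bromo-2,6-dimethylhepta-1,5-dien-3-yl (2E)-2-methylbut-2-enoate F1. Cs2CO3 in DMF at high dilution should then remove the doubly activated C8–H (α to the sulfone and vinylogous to the lactone carbonyl) selectively over C6–H, and the carbanion should alkylate the (Z)-allylic bromide in an SN2 sense to give the macrocyclic sulfone (6Z,9S,10E,11aR)-4-(benzenesulfonyl)-3-({[tert-butyl(diphenyl)silyl]oxy}methyl)-6,10-dimethyl-2-oxo-2,4,5,8,9,11a-hexahydrocyclodeca[b]furan-9-yl (2E)-2-methylbut-2-enoate F2 as a mixture of epimers at the sulfonyl carbon. Reductive desulfonylation with SmI2 (divalent samarium) in THF/MeOH at −78 °C should then give 23.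

Step 11 (one-flask butenolide assembly). What may go wrong: loss of the syn geometry of the alkenylcopper by equilibration through the allenoate before trapping, inefficient capture of gaseous formaldehyde, or competing conjugate addition to the tiglate. The fallback sets out from 14 and comes back at 18, and introduces C13 by cross-coupling instead of aldol trapping. Carbocupration of 14 with the cuprate from 16 is carried out as in step 11 but the alkenylcopper is quenched with iodine, which after lactonization should give the α-iodobutenolide (1E,3S,5Z)-7-{[tert-butyl(dimethyl)silyl]oxy}-1-{(2R)-3-[(1-ethoxyethoxy)methyl]-4-iodo-5-oxo-2,5-dihydrofuran-2-yl}-2,6-dimethylhepta-1,5-dien-3-yl (2E)-2-methylbut-2-enoate F3. Stille coupling of F3 with stannane 15 (Pd(PPh3)4, zerovalent palladium, dioxane, 90 °C) should deliver 18, which is silylated to 19 as in step 11.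

Step 9 (asymmetric alkynylation). What may go wrong: poor facial selectivity (wrong ligand sense, or mismatch with the C3 centre) or slow addition to the β,β-disubstituted enal. The fallback sets out from 12 and comes back at 14, and sets C6 by reduction instead of addition. The lithium acetylide of 13 (LiN(SiMe3)2, THF, −78 °C) is added to 12 without facial control to give methyl (4RS,5E,7S,9Z)-11-{[tert-butyl(dimethyl)silyl]oxy}-4-hydroxy-6,10-dimethyl-7-{[(2E)-2-methylbut-2-enoyl]oxy}undeca-5,9-dien-2-ynoate F4. Oxidation with Dess–Martin periodinane gives the ynone methyl (5E,7S,9Z)-11-{[tert-butyl(dimethyl)silyl]oxy}-6,10-dimethyl-7-{[(2E)-2-methylbut-2-enoyl]oxy}-4-oxoundeca-5,9-dien-2-ynoate F5. Corey–Bakshi–Shibata reduction with (R)-2-methyl-CBS-oxazaborolidine and catecholborane at −78 °C, in which the alkynyl group is expected to act as the small substituent, should then give 14.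

**Further compounds**
F1 | step 14 | (1E,3S,5Z)-1-[(2R)-3-[(benzenesulfonyl)methyl]-4-({[tert-butyl(diphenyl)silyl]oxy}methyl)-5-oxo-2,5-dihydrofuran-2-yl]-7-bromo-2,6-dimethylhepta-1,5-dien-3-yl (2E)-2-methylbut-2-enoate | C/C=C(\C)C(=O)O[C@@H](C/C=C(/C)CBr)/C(C)=C/[C@@H]1C(CS(=O)(=O)c2ccccc2)=C(CO[Si](c2ccccc2)(c2ccccc2)C(C)(C)C)C(=O)O1
F2 | step 14 | (6Z,9S,10E,11aR)-4-(benzenesulfonyl)-3-({[tert-butyl(diphenyl)silyl]oxy}methyl)-6,10-dimethyl-2-oxo-2,4,5,8,9,11a-hexahydrocyclodeca[b]furan-9-yl (2E)-2-methylbut-2-enoate, both epimers at the sulfonyl carbon | C/C=C(\C)C(=O)O[C@H]1C/C=C(/C)CC(S(=O)(=O)c3ccccc3)C2=C(CO[Si](c3ccccc3)(c3ccccc3)C(C)(C)C)C(=O)O[C@@H]2/C=C/1C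
F3 | step 11 | (1E,3S,5Z)-7-{[tert-butyl(dimethyl)silyl]oxy}-1-{(2R)-3-[(1-ethoxyethoxy)methyl]-4-iodo-5-oxo-2,5-dihydrofuran-2-yl}-2,6-dimethylhepta-1,5-dien-3-yl (2E)-2-methylbut-2-enoate | C/C=C(\C)C(=O)O[C@@H](C/C=C(/C)CO[Si](C)(C)C(C)(C)C)/C(C)=C/[C@@H]1C(COC(C)OCC)=C(I)C(=O)O1
F4 | step 9 | methyl (4RS,5E,7S,9Z)-11-{[tert-butyl(dimethyl)silyl]oxy}-4-hydroxy-6,10-dimethyl-7-{[(2E)-2-methylbut-2-enoyl]oxy}undeca-5,9-dien-2-ynoate | C/C=C(\C)C(=O)O[C@@H](C/C=C(/C)CO[Si](C)(C)C(C)(C)C)/C(C)=C/C(O)C#CC(=O)OC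
F5 | step 9 | methyl (5E,7S,9Z)-11-{[tert-butyl(dimethyl)silyl]oxy}-6,10-dimethyl-7-{[(2E)-2-methylbut-2-enoyl]oxy}-4-oxoundeca-5,9-dien-2-ynoate | C/C=C(\C)C(=O)O[C@@H](C/C=C(/C)CO[Si](C)(C)C(C)(C)C)/C(C)=C/C(=O)C#CC(=O)OC
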